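Ring B is cut at the two bonds that join its lactol‑bearing and lactone‑carbonyl‑bearing carbons to their ring neighbours. Ring B is exploited because its other four carbons carry, in order, the diaryl‑ether oxygen, the ester oxygen of the seven‑membered ring, a methyl group and the phenol oxygen: a 1,2,4‑trioxygenated 3‑methyl diene. That diene is built into a ring‑A‑fused dioxepinone enol lactone bearing an exocyclic (E)‑2‑methoxy‑1‑methylvinyl group. In one operation, cycloaddition to dibromomaleic anhydride and loss of two HBr close ring B as a hexasubstituted phthalic anhydride with all its heteroatoms attached.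

Key step: step 9

Remark: the hemiacetal carbon of a 3‑hydroxyphthalide can epimerise through its ring‑opened formyl acid, so (R) is fixed as an O‑acyl derivative and the free lactol is liberated last under neutral anhydrous conditions; it is assumed that the target then keeps its configuration when stored cold and free of acid and base.

Step 1
Reactants: 1 atraric acid (methyl 2,4‑dihydroxy‑3,6‑dimethylbenzoate)
Product: 2 methyl 2‑hydroxy‑4‑methoxy‑3,6‑dimethylbenzoate
Conditions: MeI (1.1 equiv), K2CO3 (1.1 equiv), acetone, reflux
Reagents that add atoms: iodomethane, CI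
Why: Williamson O‑methylation: the 2‑hydroxyl is tied up in a hydrogen bond to the ester carbonyl and flanked on both sides, so carbonate and one equivalent of iodomethane should alkylate only the 4‑hydroxyl.

Step 2
Reactants: 2 methyl 2‑hydroxy‑4‑methoxy‑3,6‑dimethylbenzoate
Product: 3 2‑hydroxy‑4‑methoxy‑3,6‑dimethylbenzoic acid
Conditions: KOH (5 equiv), DMSO–H2O 4:1, 90 °C; then 1 M HCl, 0 °C
Reagents that add atoms: potassium hydroxide, [K+].[OH-]
Why: BAc2 saponification; the di‑ortho‑substituted ester needs the poorly solvated hydroxide of aqueous DMSO, and the acid is liberated cold because electron‑rich salicylic acids decarboxylate when warmed in acid.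

Step 3
Reactants: 3 2‑hydroxy‑4‑methoxy‑3,6‑dimethylbenzoic acid
Product: 4 allyl 2‑hydroxy‑4‑methoxy‑3,6‑dimethylbenzoate
Conditions: allyl bromide (1.1 equiv), KHCO3 (1.2 equiv), DMF, rt
Reagents that add atoms: allyl bromide, C=CCBr
Why: SN2 O‑alkylation of the carboxylate: hydrogen carbonate deprotonates the acid but not the chelated phenol, so only the allyl ester should form, a carboxyl protection that is later removable without acid or base.

Step 4
Reactants: 5 methyl propionate
Product: 7 methyl (E)‑3‑methoxy‑2‑methylprop‑2‑enoate, via sodium formyl‑ester enolate 6 (not isolated)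
Conditions: NaH (1.1 equiv), HCO2Me (1.5 equiv), MeOH (cat.), THF, 0 °C → rt; then Me2SO4 (1.1 equiv), DMF, rt; distillation
Reagents that add atoms: methyl formate, COC=O; dimethyl sulfate, COS(=O)(=O)OC
Why: Crossed Claisen formylation gives enolate 6, which the hard electrophile dimethyl sulfate alkylates on oxygen in DMF; the E enol ether (methoxy anti to the ester) is the thermodynamically preferred isomer of such β‑methoxyacrylates, and any Z isomer can be equilibrated to it with a trace of acid.

Step 5
Reactants: 7 methyl (E)‑3‑methoxy‑2‑methylprop‑2‑enoate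
Product: 9 (E)‑1‑chloro‑4‑methoxy‑3‑methylbut‑3‑en‑2‑one, via lithium hemiketal alkoxide 8 (not isolated)
Conditions: ICH2Cl (1.3 equiv), MeLi·LiBr (1.2 equiv), THF, −78 °C; AcOH, −78 °C → rt
Reagents that add atoms: chloroiodomethane, ClCI
Why: Ester‑to‑chloromethyl‑ketone homologation: chloromethyllithium, formed in the flask by iodine–lithium exchange, adds 1,2 to the ester, and alkoxide 8 holds at −78 °C until the acidic quench, so a second addition is avoided and the E enol ether is untouched.

Step 6
Reactants: 4 allyl 2‑hydroxy‑4‑methoxy‑3,6‑dimethylbenzoate; 9 (E)‑1‑chloro‑4‑methoxy‑3‑methylbut‑3‑en‑2‑one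
Product: 10 allyl 4‑methoxy‑2‑{[(3E)‑4‑methoxy‑3‑methyl‑2‑oxobut‑3‑en‑1‑yl]oxy}‑3,6‑dimethylbenzoate
Conditions: K2CO3 (1.5 equiv), NaI (10 mol%), acetone, rt → 40 °C
Reagents that add atoms: none
Why: Williamson etherification with an α‑chloro ketone (iodide‑assisted SN2), fast enough near room temperature that carbonate should neither trigger Dieckmann‑type closure onto the hindered ester nor displace the vinylogous methoxy group.

Step 7
Reactants: 10 allyl 4‑methoxy‑2‑{[(3E)‑4‑methoxy‑3‑methyl‑2‑oxobut‑3‑en‑1‑yl]oxy}‑3,6‑dimethylbenzoate
Product: 11 4‑methoxy‑2‑{[(3E)‑4‑methoxy‑3‑methyl‑2‑oxobut‑3‑en‑1‑yl]oxy}‑3,6‑dimethylbenzoic acid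
Conditions: Pd(PPh3)4 (3 mol%), sodium p‑toluenesulfinate (1.2 equiv), THF–MeOH, rt; then cold 5% aq. NaHSO4
Reagents that add atoms: none
Why: Tsuji–Trost deallylation: Pd(0) ionises the allyl ester and the soft sulfinate traps the π‑allyl complex, freeing the acid under neutral conditions that spare the β‑methoxy enone (amine scavengers are avoided because they would exchange the vinylogous methoxy group).

Step 8
Reactants: 11 4‑methoxy‑2‑{[(3E)‑4‑methoxy‑3‑methyl‑2‑oxobut‑3‑en‑1‑yl]oxy}‑3,6‑dimethylbenzoic acid
Product: 12 8‑methoxy‑3‑[(1E)‑1‑methoxyprop‑1‑en‑2‑yl]‑6,9‑dimethyl‑5H‑1,4‑benzodioxepin‑5‑one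
Conditions: (CF3CO)2O (1.3 equiv), 2,6‑lutidine (3 equiv), CH2Cl2 (0.01 M), 0 °C → rt
Reagents that add atoms: none
Why: Dehydrative enol‑lactonisation: the mixed trifluoroacetic anhydride of this 2,6‑disubstituted, electron‑rich acid acts as an acylium donor toward the nucleophilic carbonyl oxygen of the vinylogous ester, and lutidine then removes a proton from the only enolisable position (the OCH2 group), so the seven‑membered ring should close with the new C2=C3 bond necessarily cis‑dioxygenated and the E enol ether unchanged.

Step 9
Reactants: 12 8‑methoxy‑3‑[(1E)‑1‑methoxyprop‑1‑en‑2‑yl]‑6,9‑dimethyl‑5H‑1,4‑benzodioxepin‑5‑one; 13 dibromomaleic anhydride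
Product: 15 depsidone phthalic anhydride methyl ether, via dibromo cycloadduct 14 (not isolated)
Conditions: 13 (1.3 equiv), PhMe (0.5 M), BHT (cat.), 80 °C; then Et3N (3 equiv), 0 °C → rt
Reagents that add atoms: none
Why: Heating lets the diene unit O–CH=C(O‑acyl)–C(Me)=CH–OMe of 12, raised in energy by three oxygen donors and able to reach s‑cis because both terminal oxygens point outward (ring‑enforced at C2, E at the exocyclic bond), add to electron‑poor 13 in a concerted suprafacial [4+2] cycloaddition that gives dibromide 14. Triethylamine then removes HBr twice across the two new C–C bonds, the second loss being driven by aromatisation, so ring B emerges as a benzene ring. The closest known reaction type is the benzannulation of oxygenated dienes with halogenated maleic anhydrides or haloquinones, aromatised by loss of HX. Ring B is the only ring closed, by intermolecular cycloaddition that forms both bonds from the diene termini (the future ether‑bearing and methoxy‑bearing carbons) to the two anhydride ring carbons. No stereocentre survives, since the sp3 centres of 14 are erased on aromatisation. The selectivity needed is aromatisation with retention of the aryloxy and methoxy groups; it is built in, since each oxygen‑bearing sp3 carbon of 14 is flanked only by a quaternary C–Br carbon and an sp2 carbon, leaving HBr as the sole β‑elimination available, and because 13 is symmetric both orientations give the same product.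

Step 10
Reactants: 15 depsidone phthalic anhydride methyl ether
Product: 16 depsidone phthalic anhydride phenol
Conditions: BCl3 (1 M in CH2Cl2, 2.5 equiv), CH2Cl2, −78 → 0 °C; then ice‑water
Reagents that add atoms: none
Why: Chelation‑controlled ether cleavage: boron trichloride bound to the neighbouring anhydride carbonyl delivers chloride to the ortho O‑methyl group only, so the ring A methoxy, which has no carbonyl within reach, and the ester and anhydride linkages should be left intact.

Step 11
Reactants: 16 depsidone phthalic anhydride phenol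
Product: 17 racemic depsidone lactol
Conditions: LiAlH(O‑t‑Bu)3 (2.2 equiv), THF, −78 → −40 °C; then cold 1 M HCl
Reagents that add atoms: none
Why: Half‑reduction of a cyclic anhydride to a hydroxy‑lactone: the first hydride equivalent forms the phenoxide, which turns its ortho carbonyl into a deactivated vinylogous carboxylate, so the bulky reagent should add once to the other carbonyl (next to the diaryl‑ether carbon) at low temperature without touching the hindered seven‑membered aryl ester; the new stereocentre is formed racemic.

Step 12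
Reactants: 17 racemic depsidone lactol
Product: 18 (R)‑O‑propionyl depsidone lactol
Conditions: HyperBTM (5 mol%; (2S,3R) or (2R,3S), whichever a pilot run on 17 shows to deliver the R ester), (EtCO)2O (1.2 equiv), i‑Pr2NEt (1.5 equiv), CHCl3, 0 °C
Reagents that add atoms: propionic anhydride, CCC(=O)OC(=O)CC
Why: Acylative dynamic kinetic resolution of a 3‑hydroxyphthalide: the lactol enantiomers interconvert through the ring‑opened formyl carboxylate under the amine base while the chiral acyl‑isothiouronium ion propionylates one of them faster, so the stereocentre is set by the catalyst and locked as the acylal; the chelated, doubly flanked phenol should react much more slowly.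

Step 13
Reactants: 18 (R)‑O‑propionyl depsidone lactol
Product: 19 (R)‑depsidone lactol (target; constitution of hypostictic acid)
Conditions: immobilised Candida antarctica lipase B, n‑BuOH (5 equiv), dry MTBE, 20 °C; filter, concentrate below 25 °C
Reagents that add atoms: none
Why: Lipase‑catalysed alcoholysis (transesterification) takes place at the propionyl carbonyl and not at the acetal carbon, so the R configuration is carried over unchanged, and the neutral anhydrous medium contains no base or acid to open the lactol.

Compound list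
1 | atraric acid (methyl 2,4‑dihydroxy‑3,6‑dimethylbenzoate) | COC(=O)c1c(C)cc(O)c(C)c1O | starting material
2 | methyl 2‑hydroxy‑4‑methoxy‑3,6‑dimethylbenzoate | COC(=O)c1c(C)cc(OC)c(C)c1O | intermediate
3 | 2‑hydroxy‑4‑methoxy‑3,6‑dimethylbenzoic acid | OC(=O)c1c(C)cc(OC)c(C)c1O | intermediate
4 | allyl 2‑hydroxy‑4‑methoxy‑3,6‑dimethylbenzoate | C=CCOC(=O)c1c(C)cc(OC)c(C)c1O | intermediate
5 | methyl propionate | CCC(=O)OC | starting material
6 | sodium enolate of methyl 2‑formylpropanoate | COC(=O)C(C)=C[O-].[Na+] | intermediate (not isolated)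
7 | methyl (E)‑3‑methoxy‑2‑methylprop‑2‑enoate | COC(=O)/C(C)=C/OC | intermediate
8 | lithium (3E)‑1‑chloro‑2,4‑dimethoxy‑3‑methylbut‑3‑en‑2‑olate (racemic) | COC([O-])(CCl)/C(C)=C/OC.[Li+] | intermediate (not isolated)
9 | (E)‑1‑chloro‑4‑methoxy‑3‑methylbut‑3‑en‑2‑one | O=C(CCl)/C(C)=C/OC | intermediate
10 | allyl 4‑methoxy‑2‑{[(3E)‑4‑methoxy‑3‑methyl‑2‑oxobut‑3‑en‑1‑yl]oxy}‑3,6‑dimethylbenzoate | C=CCOC(=O)c1c(C)cc(OC)c(C)c1OCC(=O)/C(C)=C/OC | intermediate
11 | 4‑methoxy‑2‑{[(3E)‑4‑methoxy‑3‑methyl‑2‑oxobut‑3‑en‑1‑yl]oxy}‑3,6‑dimethylbenzoic acid | OC(=O)c1c(C)cc(OC)c(C)c1OCC(=O)/C(C)=C/OC | intermediate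
12 | 8‑methoxy‑3‑[(1E)‑1‑methoxyprop‑1‑en‑2‑yl]‑6,9‑dimethyl‑5H‑1,4‑benzodioxepin‑5‑one (enol‑lactone diene) | COc1cc(C)c2c(c1C)OC=C(OC2=O)/C(C)=C/OC | intermediate
13 | dibromomaleic anhydride | O=C1OC(=O)C(Br)=C1Br | starting material
14 | dibromo cycloadduct: cyclohexene fused to the dioxepinone and to the anhydride, Br on both anhydride ring‑fusion carbons, flanked by CH(O‑aryl) and CH(OMe) (racemic, cis‑fused, endo/exo not assigned) | COc1cc(C)c2c(c1C)OC1C(OC2=O)=C(C)C(OC)C3(Br)C(=O)OC(=O)C13Br | intermediate (not isolated)
15 | depsidone phthalic anhydride methyl ether (ring B carries, from the ester oxygen onward, methyl, methoxy and the fused anhydride) | COc1cc(C)c2c(c1C)Oc1c(c(C)c(OC)c3C(=O)OC(=O)c13)OC2=O | intermediate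
16 | depsidone phthalic anhydride phenol (15 with ring B methoxy replaced by hydroxy) | COc1cc(C)c2c(c1C)Oc1c(c(C)c(O)c3C(=O)OC(=O)c13)OC2=O | intermediate
17 | racemic depsidone lactol (CH(OH) next to the diaryl‑ether carbon, lactone C=O next to the phenol) | COc1cc(C)c2c(c1C)Oc1c(c(C)c(O)c3c1C(O)OC3=O)OC2=O | intermediate
18 | (R)‑O‑propionyl depsidone lactol | COc1cc(C)c2c(c1C)Oc1c(c(C)c(O)c3c1[C@H](OC(=O)CC)OC3=O)OC2=O | intermediate
19 | (R)‑depsidone lactol | COc1cc(C)c2c(c1C)Oc1c(c(C)c(O)c3c1[C@H](O)OC3=O)OC2=O | target

Total step count: 13. Longest linear sequence: 11 steps (steps 1–3 and 6–13 from atraric acid); the side chain (steps 4–5) joins at step 6.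

Steps most likely to fail

Step 9. The cycloaddition to the tetrasubstituted dienophile may be too slow to outrun thermal decay of the enol‑ester diene, or the adduct may resist dehydrobromination where hydrogen and bromine are cis. Fallback: 12 is heated instead with di‑tert‑butyl acetylenedicarboxylate to give the cyclohexa‑1,4‑diene diester F1. After the cycloaddition DDQ is added at room temperature and dehydrogenates F1 to the di‑tert‑butyl phthalate F2. Trifluoroacetic acid in CH2Cl2 cleaves both tert‑butyl esters to the phthalic diacid F3, and warm acetic anhydride closes F3 to anhydride 15, where the route resumes.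

Step 8. Acylation may occur at the α‑aryloxy carbon instead of at oxygen (closure to a five‑membered benzofuranone), the activated acid may react intermolecularly, or the enol ether may be lost to the acid that is released. Fallback: the enol geometry and the oxygen nucleophile are fixed before the acyl donor is unmasked. Keto ester 10 is enolised under soft conditions (TBSOTf, Et3N, CH2Cl2) to the (1Z,3E)‑silyl dienol ether allyl ester F4. Pd(0)/sulfinate deallylation with a buffered work‑up gives the silyl dienol ether acid F5, and cyanuric fluoride–pyridine converts it into the acyl fluoride F6. A catalytic anhydrous fluoride source (tetrabutylammonium difluorotriphenylsilicate) then triggers desilylative O‑acylation of the silyl enol ether by the acyl fluoride, closing enol lactone 12.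

Step 12. Enantiodiscrimination by the small‑molecule catalyst may be insufficient on this crowded lactol, or the phenol may be acylated in competition. Fallback: the configuration is secured by separation instead of catalyst control. Lactol 17 is peracetylated (Ac2O, pyridine, DMAP) to the racemic diacetate F7, whose acylal stereocentre no longer epimerises. Preparative chromatography on a chiral stationary phase gives the (R)‑diacetate F8 and the (S)‑diacetate F9. F8 is deacetylated at both oxygens by the lipase alcoholysis of step 13 to give 19. F9 is returned to racemic 17 by the same alcoholysis followed by brief amine‑mediated equilibration.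

Further compounds
F1 | step 9 | di‑tert‑butyl cyclohexa‑1,4‑diene‑1,2‑dicarboxylate adduct of 12 (racemic) | COc1cc(C)c2c(c1C)OC1C(OC2=O)=C(C)C(OC)C(C(=O)OC(C)(C)C)=C1C(=O)OC(C)(C)C
F2 | step 9 | depsidone di‑tert‑butyl phthalate (ring B methyl ether) | COc1cc(C)c2c(c1C)Oc1c(c(C)c(OC)c(C(=O)OC(C)(C)C)c1C(=O)OC(C)(C)C)OC2=O
F3 | step 9 | depsidone phthalic diacid (ring B methyl ether) | COc1cc(C)c2c(c1C)Oc1c(c(C)c(OC)c(C(O)=O)c1C(O)=O)OC2=O
F4 | step 8 | allyl 2‑{[(1Z,3E)‑2‑(tert‑butyldimethylsilyloxy)‑4‑methoxy‑3‑methylbuta‑1,3‑dien‑1‑yl]oxy}‑4‑methoxy‑3,6‑dimethylbenzoate | C=CCOC(=O)c1c(C)cc(OC)c(C)c1O/C=C(\O[Si](C)(C)C(C)(C)C)/C(C)=C/OC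
F5 | step 8 | 2‑{[(1Z,3E)‑2‑(tert‑butyldimethylsilyloxy)‑4‑methoxy‑3‑methylbuta‑1,3‑dien‑1‑yl]oxy}‑4‑methoxy‑3,6‑dimethylbenzoic acid | OC(=O)c1c(C)cc(OC)c(C)c1O/C=C(\O[Si](C)(C)C(C)(C)C)/C(C)=C/OC
F6 | step 8 | 2‑{[(1Z,3E)‑2‑(tert‑butyldimethylsilyloxy)‑4‑methoxy‑3‑methylbuta‑1,3‑dien‑1‑yl]oxy}‑4‑methoxy‑3,6‑dimethylbenzoyl fluoride | FC(=O)c1c(C)cc(OC)c(C)c1O/C=C(\O[Si](C)(C)C(C)(C)C)/C(C)=C/OC
F7 | step 12 | racemic depsidone lactol diacetate | COc1cc(C)c2c(c1C)Oc1c(c(C)c(OC(C)=O)c3c1C(OC(C)=O)OC3=O)OC2=O
F8 | step 12 | (R)‑depsidone lactol diacetate | COc1cc(C)c2c(c1C)Oc1c(c(C)c(OC(C)=O)c3c1[C@H](OC(C)=O)OC3=O)OC2=O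
F9 | step 12 | (S)‑depsidone lactol diacetate | COc1cc(C)c2c(c1C)Oc1c(c(C)c(OC(C)=O)c3c1[C@@H](OC(C)=O)OC3=O)OC2=O
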